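## Retrosynthetic overview

1. The strategy rests on the ketone carbon C7. It is bonded to C3 of the pyridone (ring A), a carbon wedged between the oxygen-bearing C2 and C4, and to C8 of the all-E C8–C13 triene. C7 is therefore supplied as carbon monoxide, and C3–C7 and C7–C8 are made together from a ring-A C3 iodide and a C8 trienylstannane.
2. Ring-A iodide: the C5–C1' bond comes from adding a C5 pyridyllithium to 4-silyloxycyclohexanone (ring B), followed by C3 lithiation–iodination. The C5 anion is made from the 5-bromide because deprotonation would go to C3. O2 and O4 are masked as 2-(trimethylsilyl)ethyl ethers, because cleaving methyl ethers needs boron or silicon halides that would ionise the tertiary C1' carbinol and strip the silyl ethers.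
3. Stannane: C14 is set by auxiliary-controlled hydroxymethylation of a butanoyl imide, a vinylogous HWE reaction delivers C9–C12 and forms C12=C13, and C8=C9 comes from chromium-mediated stannyl olefination.
4. Endgame: one fluoride treatment frees both ring-A oxygens and both alcohols, then N1 is hydroxylated by O-silylation and peroxomolybdenum oxidation.
5. No ring is formed. Ring A (pyridine) and ring B (cyclohexane) are bought intact and joined in step 2.

Key step: step 14

Numbering used: ring A is N1, C2 (O), C3 (acyl), C4 (O), C5 (cyclohexyl), C6. The ketone carbon is C7, the triene is C8–C13 and the side-chain stereocentre is C14. Ring B has C1' (tertiary carbinol) and C4' (secondary carbinol).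

Assumption: the hindered tertiary C1' hydroxyl is taken to stay free under N,O-bis(trimethylsilyl)acetamide at room temperature. If it is silylated as well, that ether is cleaved in the same closing hydrolysis and the outcome is unchanged.

## Route

**Step 1**
Reactants: 1 5-bromo-2,4-dichloropyridine
Product: 2 5-bromo-2,4-bis[2-(trimethylsilyl)ethoxy]pyridine
Conditions: Me3SiCH2CH2OH (2.5 equiv), NaH (2.6 equiv), THF–DMF, 0 → 60 °C
Reagents that add atoms: 2-(trimethylsilyl)ethanol, C[Si](C)(C)CCO
Why: Double nucleophilic aromatic substitution (SNAr) by the sodium alkoxide displaces C4–Cl (para to N) and then, on warming, C2–Cl (ortho to N and para to the anion-stabilising bromine), whereas C5–Br sits meta to N and is not activated, and the ethers so installed can later be removed by fluoride alone.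

**Step 2**
Reactants: 2 5-bromo-2,4-bis[2-(trimethylsilyl)ethoxy]pyridine; 3 4-(tert-butyldimethylsilyloxy)cyclohexanone
Product: 5 cis-4-(tert-butyldimethylsilyloxy)-1-{4,6-bis[2-(trimethylsilyl)ethoxy]pyridin-3-yl}cyclohexan-1-ol (1-OH and 4-OSi on the same ring face), via pyridin-3-yllithium 4 (not isolated)
Conditions: n-BuLi (1.05 equiv), Et2O–THF, −78 °C, 15 min; 3, −78 → −40 °C; H2O; chromatographic removal of the trans isomer
Reagents that add atoms: none
Why: Bromine–lithium exchange places the carbanion at C5 (deprotonation would instead occur at C3 between the two alkoxy groups), and 1,2-addition of this ortho-substituted aryllithium along the less encumbered equatorial trajectory of the chair with an equatorial silyloxy group should put the new C1' hydroxyl axial and thus cis to the C4' oxygen, the minor trans adduct being separable on silica.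

**Step 3**
Reactants: 5 cis-4-(tert-butyldimethylsilyloxy)-1-{4,6-bis[2-(trimethylsilyl)ethoxy]pyridin-3-yl}cyclohexan-1-ol
Product: 7 cis-4-(tert-butyldimethylsilyloxy)-1-{5-iodo-4,6-bis[2-(trimethylsilyl)ethoxy]pyridin-3-yl}cyclohexan-1-ol, via C3-lithiated lithium alkoxide 6 (not isolated)
Conditions: n-BuLi (2.3 equiv), THF, −78 → −20 °C; I2 (1.2 equiv), THF, −78 °C; aq Na2S2O3
Reagents that add atoms: iodine, [I][I]
Why: Directed ortho-metalation followed by iodinolysis, in which the first equivalent of base forms the alkoxide, the second removes C3–H (the only ring proton flanked and coordinated by two alkoxy oxygens), and the aryllithium is quenched by iodine at low temperature without touching the silicon groups.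

**Step 4**
Reactants: 8 (R)-4-benzyloxazolidin-2-one; 9 butanoyl chloride
Product: 10 (R)-4-benzyl-3-butanoyloxazolidin-2-one
Conditions: Et3N (1.3 equiv), DMAP (10 mol %), CH2Cl2, 0 °C → rt
Reagents that add atoms: none
Why: DMAP-catalysed N-acylation of the oxazolidinone by the acid chloride is a standard way to load an Evans auxiliary without strong base.

**Step 5**
Reactants: 10 (R)-4-benzyl-3-butanoyloxazolidin-2-one; 11 1,3,5-trioxane
Product: 13 (R)-4-benzyl-3-[(S)-2-(hydroxymethyl)butanoyl]oxazolidin-2-one, via trichlorotitanium Z-enolate 12 (not isolated)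
Conditions: TiCl4 (1.05 equiv), iPr2NEt (1.15 equiv), CH2Cl2, 0 °C; 11 (1.2 equiv), then TiCl4 (1.05 equiv), 0 °C; H2O
Reagents that add atoms: none
Why: Evans titanium-enolate hydroxymethylation (an aldol-type addition to TiCl4-activated trioxane as the formaldehyde source), in which the chelated Z-enolate 12 is attacked on the face away from the C4 benzyl group of the (R)-auxiliary, setting the (S)-configured α-carbon that becomes C14 of the target.

**Step 6**
Reactants: 13 (R)-4-benzyl-3-[(S)-2-(hydroxymethyl)butanoyl]oxazolidin-2-one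
Product: 14 (R)-4-benzyl-3-[(S)-2-(tert-butyldimethylsilyloxymethyl)butanoyl]oxazolidin-2-one
Conditions: TBSCl (1.2 equiv), imidazole (2 equiv), CH2Cl2, rt
Reagents that add atoms: tert-butyldimethylsilyl chloride, CC(C)(C)[Si](C)(C)Cl
Why: Standard imidazole-mediated silylation of a primary alcohol is mild enough to avoid retro-aldol loss of formaldehyde and epimerisation of the β-hydroxy imide.

**Step 7**
Reactants: 14 (R)-4-benzyl-3-[(S)-2-(tert-butyldimethylsilyloxymethyl)butanoyl]oxazolidin-2-one
Product: 15 (R)-2-(tert-butyldimethylsilyloxymethyl)butan-1-ol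
Conditions: LiBH4 (1.5 equiv), H2O (1 equiv), Et2O–THF, 0 °C; pH 7 buffer
Reagents that add atoms: none
Why: Reductive cleavage of the N-acyloxazolidinone by borohydride at the exocyclic carbonyl gives the primary alcohol and returns the auxiliary, and the cold, near-neutral work-up prevents the O-to-O silyl shift that would racemise this pseudo-symmetric diol derivative.

**Step 8**
Reactants: 15 (R)-2-(tert-butyldimethylsilyloxymethyl)butan-1-ol
Product: 16 (S)-2-(tert-butyldimethylsilyloxymethyl)butanal
Conditions: TEMPO (10 mol %), PhI(OAc)2 (1.1 equiv), CH2Cl2, rt; used at once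
Reagents that add atoms: none
Why: Oxoammonium (TEMPO/PhI(OAc)2) oxidation stops at the aldehyde and runs without amine base, so the α-stereocentre should not epimerise and the β-silyloxy group should not be eliminated (the descriptor changes from R to S only through the priority rules).

**Step 9**
Reactants: 16 (S)-2-(tert-butyldimethylsilyloxymethyl)butanal; 17 triethyl (E)-4-phosphonocrotonate
Product: 19 ethyl (2E,4E,6R)-6-(tert-butyldimethylsilyloxymethyl)octa-2,4-dienoate, via lithiated phosphonate 18 (not isolated)
Conditions: 17 (1.3 equiv), LiN(SiMe3)2 (1.25 equiv), THF, −78 °C; 16, −78 → 0 °C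
Reagents that add atoms: none
Why: Vinylogous Horner–Wadsworth–Emmons olefination, in which the preformed lithium phosphonate 18 (no excess base) adds at low temperature and the reversible addition of the stabilised anion favours E geometry at the new C12=C13 bond while the E crotonate bond (C10=C11) is carried over, minor Z isomers being removed by chromatography.

**Step 10**
Reactants: 19 ethyl (2E,4E,6R)-6-(tert-butyldimethylsilyloxymethyl)octa-2,4-dienoate
Product: 20 (2E,4E,6R)-6-(tert-butyldimethylsilyloxymethyl)octa-2,4-dien-1-ol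
Conditions: iBu2AlH (2.3 equiv), CH2Cl2, −78 °C; aq potassium sodium tartrate
Reagents that add atoms: none
Why: 1,2-Reduction of the conjugated ester by iBu2AlH at low temperature gives the allylic alcohol without touching the diene or the silyl ether.

**Step 11**
Reactants: 20 (2E,4E,6R)-6-(tert-butyldimethylsilyloxymethyl)octa-2,4-dien-1-ol
Product: 21 (2E,4E,6R)-6-(tert-butyldimethylsilyloxymethyl)octa-2,4-dienal
Conditions: activated MnO2 (excess), CH2Cl2, rt
Reagents that add atoms: none
Why: Chemoselective MnO2 oxidation of the dienylic alcohol gives the dienal under neutral heterogeneous conditions that preserve the alkene geometry and the C14 centre.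

**Step 12**
Reactants: 22 dibromomethane; 23 tributyltin chloride
Product: 25 tributyl(dibromomethyl)stannane, via dibromomethyllithium 24 (not isolated)
Conditions: LiN(iPr)2 (1.0 equiv), THF–Et2O, −95 °C; 23, −95 °C → rt
Reagents that add atoms: none
Why: Deprotonation of dibromomethane to the carbenoid 24 at very low temperature, followed by nucleophilic substitution at tin, gives the geminal dihalide needed for the chromium olefination.

**Step 13**
Reactants: 21 (2E,4E,6R)-6-(tert-butyldimethylsilyloxymethyl)octa-2,4-dienal; 25 tributyl(dibromomethyl)stannane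
Product: 28 tributyl[(1E,3E,5E,7R)-7-(tert-butyldimethylsilyloxymethyl)nona-1,3,5-trienyl]stannane, via tributyl(diiodomethyl)stannane 26 (not isolated), via geminal dichromium reagent 27 (not isolated)
Conditions: CrCl2 (10 equiv), LiI (4 equiv), 25 (2 equiv), THF–DMF, rt, dark; Et3N-deactivated silica
Reagents that add atoms: none
Why: Takai-type olefination in its stannyl (Hodgson) variant, in which halide exchange with LiI gives 26, CrCl2 reduces it to the geminal dichromium nucleophile 27, and addition to the aldehyde followed by elimination from the less crowded adduct should make the new C8=C9 bond E, while the non-basic medium leaves C14 and the existing diene unchanged.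

**Step 14**
Reactants: 7 cis-4-(tert-butyldimethylsilyloxy)-1-{5-iodo-4,6-bis[2-(trimethylsilyl)ethoxy]pyridin-3-yl}cyclohexan-1-ol; 28 tributyl[(1E,3E,5E,7R)-7-(tert-butyldimethylsilyloxymethyl)nona-1,3,5-trienyl]stannane; 29 carbon monoxide
Product: 30 (2E,4E,6E,8R)-1-{5-[cis-4-(tert-butyldimethylsilyloxy)-1-hydroxycyclohexyl]-2,4-bis[2-(trimethylsilyl)ethoxy]pyridin-3-yl}-8-(tert-butyldimethylsilyloxymethyl)deca-2,4,6-trien-1-one
Conditions: Pd(PPh3)4 (10 mol %), CuI (30 mol %), 28 (1.3 equiv), CO (5 bar), BHT (cat), 1,4-dioxane, 60 °C, dark; K2CO3-doped silica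
Reagents that add atoms: none
Why: Zerovalent palladium from Pd(PPh3)4 inserts into the C3–I bond of 7, CO migrates into the crowded aryl–palladium bond to give an aroylpalladium iodide, the trienyl group of 28 is handed over from tin (CuI takes up free PPh3 and speeds this slow step), and reductive elimination releases 30, so that C3–C7 and C7–C8 are made in one operation. The closest known reaction type is the carbonylative Stille coupling of aryl iodides with alkenylstannanes to aryl alkenyl ketones, including its copper-assisted variants for hindered partners. No ring is closed and no stereocentre is created, and C14 and the cis ring-B pair are spectators remote from the metal. The first selectivity needed is ketone formation over direct C3–C8 coupling: the two ortho alkoxy groups make transmetalation at the arylpalladium stage slow, CO insertion relieves strain, and 5 bar of CO keeps the acyl form populated. The second is the all-E geometry, which should hold because alkenyl transfer from tin and reductive elimination proceed with retention, and 60 °C in the dark with BHT limits isomerisation of the trienone. The tertiary hydroxyl is too hindered and too remote (meta) to trap the acylpalladium, and the silyl and 2-(trimethylsilyl)ethyl ethers are inert in the neutral medium.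

**Step 15**
Reactants: 30 (2E,4E,6E,8R)-1-{5-[cis-4-(tert-butyldimethylsilyloxy)-1-hydroxycyclohexyl]-2,4-bis[2-(trimethylsilyl)ethoxy]pyridin-3-yl}-8-(tert-butyldimethylsilyloxymethyl)deca-2,4,6-trien-1-one
Product: 31 4-hydroxy-5-(cis-1,4-dihydroxycyclohexyl)-3-[(2E,4E,6E,8R)-8-(hydroxymethyl)deca-2,4,6-trienoyl]pyridin-2(1H)-one
Conditions: Bu4NF (8 equiv, 1 M in THF), THF, 0 °C → rt; AcOH
Reagents that add atoms: none
Why: Fluoride-induced desilylation, in which the two Me3SiCH2CH2–O groups (vinylogous ester and imidate oxygens of the 3-acylpyridine, hence good leaving groups) fragment by β-elimination to ethylene and the pyridone while both TBS ethers are cleaved in the same pot, all without acid, so the ionisable C1' carbinol survives, and the pyridinolate anion formed first lowers the acidity of the trienone toward the basic fluoride.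

**Step 16**
Reactants: 31 4-hydroxy-5-(cis-1,4-dihydroxycyclohexyl)-3-[(2E,4E,6E,8R)-8-(hydroxymethyl)deca-2,4,6-trienoyl]pyridin-2(1H)-one
Product: 34 1,4-dihydroxy-5-(cis-1,4-dihydroxycyclohexyl)-3-[(2E,4E,6E,8R)-8-(hydroxymethyl)deca-2,4,6-trienoyl]pyridin-2(1H)-one (target), via tetrakis(trimethylsilyl) derivative 32 (not isolated), via N-silyloxy pyridone 33 (not isolated)
Conditions: N,O-bis(trimethylsilyl)acetamide (10 equiv), MeCN–CH2Cl2, rt, then evaporation; MoO(O2)2·pyridine·HMPA (1.5 equiv), CH2Cl2, 0 °C → rt, dark; aq Na4EDTA; citric acid (cat), MeOH–H2O, rt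
Reagents that add atoms: MoO(O2)2·pyridine·HMPA (one oxygen atom), O=[Mo]12(OO1)OO2.c1ccncc1.CN(C)P(=O)(N(C)C)N(C)C; N,O-bis(trimethylsilyl)acetamide (its Me3Si groups stay only in 32 and 33), CC(=N[Si](C)(C)C)O[Si](C)(C)C
Why: Oxidation of an O-silylated lactam to the cyclic hydroxamic acid by an oxodiperoxomolybdenum complex, in which silylation turns the pyridone into the 2,4-bis(silyloxy)pyridine 32 whose ring nitrogen can take an oxygen atom from a peroxo ligand, a silyl shift gives 33, the electron-poor trienone (a motif known to tolerate this reagent in related polyenoyl pyridones) should be spared, and mild hydrolysis strips all Me3Si groups.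

## Compound list

| No. | Name | SMILES | Role |
|---|---|---|---|
| 1 | 5-bromo-2,4-dichloropyridine | Clc1cc(Cl)c(Br)cn1 | starting material |
| 2 | 5-bromo-2,4-bis[2-(trimethylsilyl)ethoxy]pyridine | C[Si](C)(C)CCOc1cc(OCC[Si](C)(C)C)c(Br)cn1 | intermediate |
| 3 | 4-(tert-butyldimethylsilyloxy)cyclohexanone | O=C1CCC(O[Si](C)(C)C(C)(C)C)CC1 | starting material |
| 4 | {4,6-bis[2-(trimethylsilyl)ethoxy]pyridin-3-yl}lithium | [Li]c1cnc(OCC[Si](C)(C)C)cc1OCC[Si](C)(C)C | intermediate |
| 5 | cis-4-(tert-butyldimethylsilyloxy)-1-{4,6-bis[2-(trimethylsilyl)ethoxy]pyridin-3-yl}cyclohexan-1-ol | C[Si](C)(C)CCOc1cc(OCC[Si](C)(C)C)c(cn1)[C@]1(O)CC[C@@H](O[Si](C)(C)C(C)(C)C)CC1 | intermediate |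
| 6 | C3-lithiated lithium alkoxide of 5 | [Li]c1c(OCC[Si](C)(C)C)ncc(c1OCC[Si](C)(C)C)[C@]1(O[Li])CC[C@@H](O[Si](C)(C)C(C)(C)C)CC1 | intermediate |
| 7 | cis-4-(tert-butyldimethylsilyloxy)-1-{5-iodo-4,6-bis[2-(trimethylsilyl)ethoxy]pyridin-3-yl}cyclohexan-1-ol | C[Si](C)(C)CCOc1ncc(c(OCC[Si](C)(C)C)c1I)[C@]1(O)CC[C@@H](O[Si](C)(C)C(C)(C)C)CC1 | intermediate |
| 8 | (R)-4-benzyloxazolidin-2-one | O=C1N[C@H](Cc2ccccc2)CO1 | starting material |
| 9 | butanoyl chloride | CCCC(=O)Cl | starting material |
| 10 | (R)-4-benzyl-3-butanoyloxazolidin-2-one | CCCC(=O)N1[C@H](Cc2ccccc2)COC1=O | intermediate |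
| 11 | 1,3,5-trioxane | C1OCOCO1 | starting material |
| 12 | trichlorotitanium Z-enolate of 10 | CC/C=C(\O[Ti](Cl)(Cl)Cl)N1[C@H](Cc2ccccc2)COC1=O | intermediate |
| 13 | (R)-4-benzyl-3-[(S)-2-(hydroxymethyl)butanoyl]oxazolidin-2-one | CC[C@H](C(=O)N1[C@H](Cc2ccccc2)COC1=O)CO | intermediate |
| 14 | (R)-4-benzyl-3-[(S)-2-(tert-butyldimethylsilyloxymethyl)butanoyl]oxazolidin-2-one | CC[C@H](C(=O)N1[C@H](Cc2ccccc2)COC1=O)CO[Si](C)(C)C(C)(C)C | intermediate |
| 15 | (R)-2-(tert-butyldimethylsilyloxymethyl)butan-1-ol | CC[C@H](CO)CO[Si](C)(C)C(C)(C)C | intermediate |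
| 16 | (S)-2-(tert-butyldimethylsilyloxymethyl)butanal | CC[C@H](C=O)CO[Si](C)(C)C(C)(C)C | intermediate |
| 17 | triethyl (E)-4-phosphonocrotonate | CCOC(=O)/C=C/CP(=O)(OCC)OCC | starting material |
| 18 | lithium salt of 17 | [Li+].CCOC(=O)/C=C/[CH-]P(=O)(OCC)OCC | intermediate |
| 19 | ethyl (2E,4E,6R)-6-(tert-butyldimethylsilyloxymethyl)octa-2,4-dienoate | CC[C@H](/C=C/C=C/C(=O)OCC)CO[Si](C)(C)C(C)(C)C | intermediate |
| 20 | (2E,4E,6R)-6-(tert-butyldimethylsilyloxymethyl)octa-2,4-dien-1-ol | CC[C@H](/C=C/C=C/CO)CO[Si](C)(C)C(C)(C)C | intermediate |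
| 21 | (2E,4E,6R)-6-(tert-butyldimethylsilyloxymethyl)octa-2,4-dienal | CC[C@H](/C=C/C=C/C=O)CO[Si](C)(C)C(C)(C)C | intermediate |
| 22 | dibromomethane | BrCBr | starting material |
| 23 | tributyltin chloride | CCCC[Sn](Cl)(CCCC)CCCC | starting material |
| 24 | dibromomethyllithium | [Li]C(Br)Br | intermediate |
| 25 | tributyl(dibromomethyl)stannane | CCCC[Sn](CCCC)(CCCC)C(Br)Br | intermediate |
| 26 | tributyl(diiodomethyl)stannane | CCCC[Sn](CCCC)(CCCC)C(I)I | intermediate |
| 27 | geminal bis(dichlorochromio)(tributylstannyl)methane | CCCC[Sn](CCCC)(CCCC)C([Cr](Cl)Cl)[Cr](Cl)Cl | intermediate |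
| 28 | tributyl[(1E,3E,5E,7R)-7-(tert-butyldimethylsilyloxymethyl)nona-1,3,5-trienyl]stannane | CC[C@H](/C=C/C=C/C=C/[Sn](CCCC)(CCCC)CCCC)CO[Si](C)(C)C(C)(C)C | intermediate |
| 29 | carbon monoxide | [C-]#[O+] | starting material |
| 30 | (2E,4E,6E,8R)-1-{5-[cis-4-(tert-butyldimethylsilyloxy)-1-hydroxycyclohexyl]-2,4-bis[2-(trimethylsilyl)ethoxy]pyridin-3-yl}-8-(tert-butyldimethylsilyloxymethyl)deca-2,4,6-trien-1-one | CC[C@H](/C=C/C=C/C=C/C(=O)c1c(OCC[Si](C)(C)C)ncc(c1OCC[Si](C)(C)C)[C@]1(O)CC[C@@H](O[Si](C)(C)C(C)(C)C)CC1)CO[Si](C)(C)C(C)(C)C | intermediate |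
| 31 | 4-hydroxy-5-(cis-1,4-dihydroxycyclohexyl)-3-[(2E,4E,6E,8R)-8-(hydroxymethyl)deca-2,4,6-trienoyl]pyridin-2(1H)-one | CC[C@H](/C=C/C=C/C=C/C(=O)c1c(O)c([C@]2(O)CC[C@@H](O)CC2)c[nH]c1=O)CO | intermediate |
| 32 | O2,O4,O4',O(primary)-tetrakis(trimethylsilyl) derivative of 31 (pyridine form) | CC[C@H](/C=C/C=C/C=C/C(=O)c1c(O[Si](C)(C)C)ncc(c1O[Si](C)(C)C)[C@]1(O)CC[C@@H](O[Si](C)(C)C)CC1)CO[Si](C)(C)C | intermediate |
| 33 | 1-(trimethylsilyloxy)pyridin-2-one carrying the O4, O4' and primary Me3Si ethers | CC[C@H](/C=C/C=C/C=C/C(=O)c1c(O[Si](C)(C)C)c(cn(O[Si](C)(C)C)c1=O)[C@]1(O)CC[C@@H](O[Si](C)(C)C)CC1)CO[Si](C)(C)C | intermediate |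
| 34 | 1,4-dihydroxy-5-(cis-1,4-dihydroxycyclohexyl)-3-[(2E,4E,6E,8R)-8-(hydroxymethyl)deca-2,4,6-trienoyl]pyridin-2(1H)-one | CC[C@H](/C=C/C=C/C=C/C(=O)c1c(O)c([C@]2(O)CC[C@@H](O)CC2)cn(O)c1=O)CO | target |

## Step count

- Total step count: 16. Steps 1–3 make the iodide, steps 4–11 the dienal, step 12 the tin reagent and step 13 the stannane. Step 14 is the union and steps 15–16 are the endgame.
- Longest linear sequence: 12 steps (steps 4–11, then 13–16).

## Steps most likely to fail

**Step 14.**
- What may go wrong: oxidative addition and transmetalation at the doubly ortho-alkoxylated C3 may be sluggish under CO. Direct aryl–trienyl coupling, homocoupling or protodestannylation of the stannane, and E/Z drift could then outrun ketone formation.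
- Fallback: this abandons CO and brings C7 in as an aldehyde carbon. It sets out from 21 and 5 and returns at 30.
- Wittig homologation of 21 with (triphenylphosphoranylidene)acetaldehyde in warm toluene gives (2E,4E,6E,8R)-8-(tert-butyldimethylsilyloxymethyl)deca-2,4,6-trienal F1.
- The dilithio species 6, raised from 5 exactly as in step 3, is added to F1 at −78 °C. This gives the C7 carbinol F2 as a mixture of C7 epimers.
- MnO2 oxidation of this alcohol, which is both pyridylic and trienylic, erases the C7 centre and gives 30.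

**Step 16.**
- What may go wrong: oxygen transfer to the weakly nucleophilic nitrogen of the acylated bis(silyloxy)pyridine may be incomplete. Epoxidation at the distal C12=C13 alkene may compete, and the product hydroxamic acid may bind tightly to molybdenum.
- Fallback: this installs the N–O bond before the triene exists. It sets out from 7 and returns at 34.
- Peracid oxidation of 7 (mCPBA, CH2Cl2, rt) gives the pyridine N-oxide of the iodide F3.
- Carbonylative Stille coupling of F3 with 28 and 29 under the conditions of step 14 gives the N-oxide of the trienone F4.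
- Bu4NF as in step 15 then removes all four silicon-based groups. Loss of the O2 alkyl group from a 2-alkoxypyridine N-oxide delivers the 1-hydroxy-2-pyridone tautomer, which is 34, directly.

**Step 2.**
- What may go wrong: facial selectivity may be poor, because 4-silyloxycyclohexanone also populates the chair with an axial silyloxy group and aryl nucleophiles discriminate only modestly between the two trajectories. Enolisation of the ketone by the basic aryllithium may add to the loss.
- Fallback: this moves the stereodefining event to a ketone reduction. It sets out from 2 (through 4) and returns at 5.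
- Addition of 4 to 1,4-dioxaspiro[4.5]decan-8-one gives the achiral ketal carbinol F5.
- Mild deketalisation (pyridinium p-toluenesulfonate, aq acetone) gives 4-hydroxy-4-pyridylcyclohexanone F6. The basic ring nitrogen takes up the proton and so disfavours ionisation at C1'.
- In F6 the chair is locked with the pyridyl group equatorial and the C1' hydroxyl axial. Axial delivery of a small hydride (NaBH4, MeOH, −40 °C) should therefore give the equatorial C4' alcohol, the cis-1,4-diol F7.
- TBSCl with imidazole silylates only the secondary hydroxyl and gives 5.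

## Further compounds

F1 | step 14 | (2E,4E,6E,8R)-8-(tert-butyldimethylsilyloxymethyl)deca-2,4,6-trienal | CC[C@H](/C=C/C=C/C=C/C=O)CO[Si](C)(C)C(C)(C)C
F2 | step 14 | (2E,4E,6E,8R)-1-{5-[cis-4-(tert-butyldimethylsilyloxy)-1-hydroxycyclohexyl]-2,4-bis[2-(trimethylsilyl)ethoxy]pyridin-3-yl}-8-(tert-butyldimethylsilyloxymethyl)deca-2,4,6-trien-1-ol (C7 epimers) | CC[C@H](/C=C/C=C/C=C/C(O)c1c(OCC[Si](C)(C)C)ncc(c1OCC[Si](C)(C)C)[C@]1(O)CC[C@@H](O[Si](C)(C)C(C)(C)C)CC1)CO[Si](C)(C)C(C)(C)C
F3 | step 16 | cis-4-(tert-butyldimethylsilyloxy)-1-{5-iodo-1-oxido-4,6-bis[2-(trimethylsilyl)ethoxy]pyridin-1-ium-3-yl}cyclohexan-1-ol | C[Si](C)(C)CCOc1c(I)c(OCC[Si](C)(C)C)c(c[n+]1[O-])[C@]1(O)CC[C@@H](O[Si](C)(C)C(C)(C)C)CC1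
F4 | step 16 | pyridine N-oxide of 30 | CC[C@H](/C=C/C=C/C=C/C(=O)c1c(OCC[Si](C)(C)C)c(c[n+]([O-])c1OCC[Si](C)(C)C)[C@]1(O)CC[C@@H](O[Si](C)(C)C(C)(C)C)CC1)CO[Si](C)(C)C(C)(C)C
F5 | step 2 | 8-{4,6-bis[2-(trimethylsilyl)ethoxy]pyridin-3-yl}-1,4-dioxaspiro[4.5]decan-8-ol | C[Si](C)(C)CCOc1cc(OCC[Si](C)(C)C)c(cn1)C1(O)CCC2(CC1)OCCO2
F6 | step 2 | 4-{4,6-bis[2-(trimethylsilyl)ethoxy]pyridin-3-yl}-4-hydroxycyclohexan-1-one | C[Si](C)(C)CCOc1cc(OCC[Si](C)(C)C)c(cn1)C1(O)CCC(=O)CC1
F7 | step 2 | cis-1-{4,6-bis[2-(trimethylsilyl)ethoxy]pyridin-3-yl}cyclohexane-1,4-diol | C[Si](C)(C)CCOc1cc(OCC[Si](C)(C)C)c(cn1)[C@]1(O)CC[C@@H](O)CC1
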